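Coupling partner is conserved: at any moment its charge stands as free partner, in the intermediates, in target or in decomposed reagent.

| setting | south-west | north-east | north | east | alpha | theta | delta | zeta |
|---|---|---|---|---|---|---|---|---|
| starting material | 0.10 M | 0.10 M | 0.10 M | 0.15 M | 0.10 M | 0.10 M (fed, over 10.0 min) | 0.10 M | 0.10 M |
| coupling partner | 0.10 M | 0.14 M | 0.22 M | 0.10 M | 0.100 M | 0.100 M | 0.100 M (fed, over 10.0 min) | 0.100 M |
| remark | run made earlier | run made earlier | run made earlier | run made earlier | one stirred flow tank at steady state, fed with the mixture as stated, mean residence time 10 min | a stirred flask in which starting material is dosed at a steady rate over 10.0 min without added volume, worked up at 10 min | a stirred flask in which coupling partner is dosed at a steady rate over 10.0 min without added volume, worked up at 10 min | a closed flask charged with all of it at once and left for 10 min |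
| time |  |  |  |  |  | 10 min | 10 min | 10 min |

| run | time / min | target / % |
|---|---|---|
| south-west | 0.833 | 59 |
| south-west | 2.50 | 62 |
| south-west | 5.00 | 62 |
| south-west | 8.00 | 62 |
| south-west | 10.0 | 61 |
| north-east | 2.50 | 75 |
| north-east | 5.00 | 74 |
| north-east | 8.00 | 75 |
| north-east | 10.0 | 72 |
| north-east | 12.0 | 75 |
| north | 1.00 | 84 |
| north | 2.00 | 85 |
| north | 3.00 | 87 |
| north | 6.00 | 84 |
| north | 12.0 | 85 |
| east | 2.50 | 47 |
| east | 5.00 | 50 |
| east | 8.00 | 50 |
| east | 10.0 | 48 |
| east | 12.0 | 51 |

(each reading ± 1.5 percentage points)

- in percentages every species weighs as the starting material in it: one self-condensation product counts as two
- the stated concentrations are those of everything mixed, before any reaction; amounts are the same in each set-up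
- what was read earlier has a scatter of 1.5 percentage points, one standard deviation
- on the list of suspects stand: intermediate A -> target; starting material + coupling partner <-> intermediate A; coupling partner -> decomposed reagent; coupling partner + intermediate A -> intermediate B; intermediate B <-> intermediate C; 2 starting material -> self-condensation product
- the feed brings no volume worth counting
- the earlier runs were made in a closed, stirred flask

1. the set-up with the highest amount of target at the outlet or at the end, in percent of the starting material put in ("none" if the first two lie within 2 percentage points) (alpha / theta / delta / zeta / none)
2. amount of target at the outlet or at the end, in percent of the starting material put in, alpha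
3. amount of target at the outlet or at the end, in percent of the starting material put in, theta
4. amount of target at the outlet or at the end, in percent of the starting material put in, delta
5. amount of target at the outlet or at the end, in percent of the starting material put in, zeta

Read as plateau means, east holds a lower percentage of target than south-west, 49.2% against 61.7%. Yet east turned more of its partner charge into target, 73.8% against 61.7%. The percentage is simply counted on a charge 1.50 times as large.

Taking coupling as proportional to starting material times partner, and decay as proportional to partner, partner cancels from their ratio. Target over decomposed reagent then equals the starting-material level divided by one constant. With amounts as fractions of the partner charge, self-condensation set aside and partner used up, decomposed reagent equals that constant times the logarithm of first over final starting-material level. South-west reads 0.398 and east 0.387. Their mean, 0.392, is the split level, a selectivity factor: the starting-material level at which partner divides evenly between target and decay.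

Zeta repeats south-west, so about 61.7%. Before any self-condensation, delta's slow partner feed gives the same figure, and alpha's tank, holding one level, gives 54.0%; waiting starting material should lower both. If partner lasts about 0.833 min in theta, it meets a mean level of 0.0416, which gives 9.60%.

The forecast named zeta best, with 34% for alpha, 17% for theta, 23% for delta and 62% for zeta, holding that “slow dosing or a long residence time wastes reagent”. The simulation gives zeta best, with 42.5%, 5.18%, 33.1% and 60.9% in that order.

    intermediate A → target (k = 0.425 s⁻¹)
    starting material + coupling partner ⇌ intermediate A (K = 6.78 M⁻¹, k = 3.70 M⁻¹ s⁻¹)
    coupling partner → decomposed reagent (k = 0.0479 s⁻¹)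
    coupling partner + intermediate A → intermediate B (k = 0.458 M⁻¹ s⁻¹)
    intermediate B ⇌ intermediate C (K = 0.110, k = 0.00698 s⁻¹)
    2 starting material → self-condensation product (k = 0.0551 M⁻¹ s⁻¹)

Delta decomposed 63.6% of its partner against 33.1% target, a ratio of 0.519; by its definition, the split level, read from the runs as 0.392, times that ratio is the mean starting-material level delta's partner met. The neighbour with 0.17 M of partner gives 44.1% target and a lower ratio, 0.368. Delta is not quite at rest at 10 min, with partner at 3.16%, starting material at 2.72% and self-condensation product at 64.1%. At 100 min, ten times that time, delta holds partner at 0%, starting material at 1.00%, self-condensation product at 65.6% and target at 33.3%.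

The runs stem from a simulated flask from invented constants, and the scatter is random.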